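**Retrosynthetic overview**
1. The target comes from a macrocyclic (Z)-enol carbamate that masks the C10 ketone, by late acetylation and solvolysis. C4 is set by OH-directed hydrogenation of a 4-methylidene-5-ol, and C5 by CBS reduction of the corresponding enone.
2. The only ring (14-membered) is closed at C4–C5. A vinyl triflate (from the C4 methyl ketone) is coupled with the C5 aldehyde (from a prenyl terminus) under Ni/Cr conditions.
3. The key disconnection is C12–C13. A chiral ketone homoenolate (a titanated secondary allyl carbamate, with C12 as the β-carbon of the C10 carbonyl) adds to the C13 aldehyde. This sets C12 and C13 and leaves C10 masked. A Mitsunobu acetate then inverts C13.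
4. Fragments: the C13–C4 keto aldehyde comes from (S)-limonene (source of C1). The C5–C12 allyl carbamate comes from (S)-citronellal (source of C8) and propyne.

Assumption: ring locants C1–C14 follow the atom order of the given SMILES (C1 = isopropenyl carbon), so the target is (1S,4R,5S,8S,12R,13R). These locants are used in the "Why" lines and in the macrocycle names.

**Step 1**
Reactants: 1 (S)-(−)-limonene
Product: 3 (3S)-6-oxo-3-(prop-1-en-2-yl)heptanal, via limonene 1,2-oxide 2 (not isolated)
Conditions: mCPBA (1.0 equiv), CH2Cl2, 0 °C; solvent swap, then H5IO6 (1.1 equiv), THF–H2O, 0 °C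
Reagents that add atoms: mCPBA, O=C(OO)c1cccc(Cl)c1; water, O
Why: Prilezhaev epoxidation picks the electron-richer trisubstituted ring alkene over the isopropenyl group, and periodic acid then opens the epoxide and cleaves the glycol (Malaprade cleavage); C1 comes unchanged from limonene.

**Step 2**
Reactants: 4 (S)-(−)-citronellal; 5 propyne
Product: 8 (2E,4S,6S)-6,10-dimethylundeca-2,9-dien-4-ol, via dicyclohexyl(propenyl)borane 6 (not isolated), via ethyl(propenyl)zinc 7 (not isolated)
Conditions: 5, Cy2BH, toluene, 0 °C→rt; Et2Zn, −78 °C; (+)-MIB (5 mol %), then 4, −20 °C; aqueous work-up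
Reagents that add atoms: none
Why: Oppolzer–Walsh asymmetric alkenylzinc addition (hydroboration, B-to-Zn exchange, amino-alcohol catalysis): syn-hydroboration fixes the E alkene, (+)-MIB directs Re-face attack to set the temporary C10 (S) carbinol, and C8 comes from citronellal.

**Step 3**
Reactants: 8 (2E,4S,6S)-6,10-dimethylundeca-2,9-dien-4-ol
Product: 9 (2E,4S,6S)-6,10-dimethylundeca-2,9-dien-4-yl N,N-diisopropylcarbamate
Conditions: iPr2NC(O)Cl, pyridine, 90 °C
Reagents that add atoms: N,N-diisopropylcarbamoyl chloride, CC(C)N(C(C)C)C(=O)Cl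
Why: O-carbamoylation installs the hindered, chelating group that directs and stabilises the allyl anion of the next step, and no stereocentre is touched.

**Step 4 (key step)**
Reactants: 9 (2E,4S,6S)-6,10-dimethylundeca-2,9-dien-4-yl N,N-diisopropylcarbamate; 3 (3S)-6-oxo-3-(prop-1-en-2-yl)heptanal
Product: 12 (6S,8Z,10R,11S,13S)-11-hydroxy-2,6,10-trimethyl-16-oxo-13-(prop-1-en-2-yl)heptadeca-2,8-dien-8-yl N,N-diisopropylcarbamate, via lithiated carbamate 10 (not isolated), via allyltitanium reagent 11 (not isolated)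
Conditions: n-BuLi, TMEDA, Et2O, −78 °C; ClTi(OiPr)3, −78 °C; then 3, −78 °C; aqueous work-up
Reagents that add atoms: none
Why: Hoppe homoaldol reaction: carbamate-directed deprotonation at C10 (retention) gives a configurationally stable 1-oxyallyl anion, Li→Ti exchange (inversion) gives a ketone homoenolate that attacks only the aldehyde at C12 through a Zimmerman–Traxler chair (syn-SE2′), so the C10 chirality is relayed to C12 (R), the E-crotyl geometry gives the anti C13 (S) carbinol, and C10 emerges as a (Z)-enol carbamate.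

**Step 5**
Reactants: 12 homoaldol adduct
Product: 13 (6S,8Z,10R,11R,13S)-11-acetoxy-2,6,10-trimethyl-16-oxo-13-(prop-1-en-2-yl)heptadeca-2,8-dien-8-yl N,N-diisopropylcarbamate
Conditions: AcOH, PPh3, DIAD, toluene, 0 °C→rt
Reagents that add atoms: acetic acid, CC(=O)O
Why: Mitsunobu esterification: SN2 displacement of the alkoxyphosphonium ion by acetate inverts C13 from S to R, turning the 12,13-anti adduct into the required 12,13-syn acetate in the operation that installs the ester.

**Step 6**
Reactants: 13 keto acetate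
Product: 15 (6S,8Z,10R,11R,13S)-11-acetoxy-2,6,10-trimethyl-13-(prop-1-en-2-yl)-16-(trifluoromethylsulfonyloxy)heptadeca-2,8,16-trien-8-yl N,N-diisopropylcarbamate, via kinetic lithium enolate 14 (not isolated)
Conditions: LiN(iPr)2 (1.05 equiv), THF, −78 °C; PhNTf2, −78→0 °C
Reagents that add atoms: N-phenylbis(trifluoromethanesulfonimide), O=S(=O)(N(c1ccccc1)S(=O)(=O)C(F)(F)F)C(F)(F)F
Why: Kinetic enolisation at the methyl side of the ketone (faster than deprotonation of the acetate at −78 °C) followed by O-sulfonylation gives the 1,1-disubstituted vinyl triflate (enol triflate formation).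

**Step 7**
Reactants: 15 vinyl triflate
Product: 17 (4S,6Z,8R,9R,11S)-9-acetoxy-4,8-dimethyl-1-oxo-11-(prop-1-en-2-yl)-14-(trifluoromethylsulfonyloxy)pentadeca-6,14-dien-6-yl N,N-diisopropylcarbamate, via terminal epoxide 16 (not isolated)
Conditions: mCPBA (1.0 equiv), CH2Cl2, −20 °C; then H5IO6, THF–H2O, 0 °C
Reagents that add atoms: mCPBA, O=C(OO)c1cccc(Cl)c1
Why: Prilezhaev epoxidation is fastest at the trialkyl-substituted prenyl alkene (the isopropenyl group, the acyl-deactivated enol carbamate and the vinyl triflate react more slowly), and periodic acid cleavage of the epoxide (Malaprade type) frees the C5 aldehyde and acetone.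

**Step 8**
Reactants: 17 aldehyde vinyl triflate
Product: 18 (1S,8S,10Z,12R,13R)-13-acetoxy-5-hydroxy-8,12-dimethyl-4-methylidene-1-(prop-1-en-2-yl)cyclotetradec-10-en-10-yl N,N-diisopropylcarbamate (C5 epimers)
Conditions: CrCl2 (8 equiv), NiCl2 (1 mol % of the CrCl2), DMSO–THF, 2 mM, syringe-pump addition, rt
Reagents that add atoms: none
Why: Nozaki–Hiyama–Kishi macrocyclisation: zerovalent nickel inserts into the C–OTf bond, and the derived alkenylchromium species adds only to the aldehyde under high dilution, closing the 14-membered ring at C4–C5; the unselective C5 carbinol is corrected in steps 9 and 10.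

**Step 9**
Reactants: 18 macrocyclic allylic alcohol
Product: 19 (1S,8S,10Z,12R,13R)-13-acetoxy-8,12-dimethyl-4-methylidene-5-oxo-1-(prop-1-en-2-yl)cyclotetradec-10-en-10-yl N,N-diisopropylcarbamate
Conditions: Dess–Martin periodinane, CH2Cl2, 0 °C→rt
Reagents that add atoms: none
Why: Dess–Martin oxidation converges both C5 epimers on one α-methylene ketone under neutral conditions that leave the acetate, the enol carbamate and the alkenes alone.

**Step 10**
Reactants: 19 macrocyclic enone
Product: 20 (1S,5S,8S,10Z,12R,13R)-13-acetoxy-5-hydroxy-8,12-dimethyl-4-methylidene-1-(prop-1-en-2-yl)cyclotetradec-10-en-10-yl N,N-diisopropylcarbamate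
Conditions: (R)-Me-CBS oxazaborolidine (30 mol %), catecholborane, toluene, −78 °C
Reagents that add atoms: none
Why: Corey–Bakshi–Shibata reduction: the branched alkenyl side acts as the large group and the C6 methylene as the small one, so the (R)-catalyst delivers hydride to give the (5S)-alcohol, and catecholborane at −78 °C does not hydroborate the isopropenyl group.

**Step 11**
Reactants: 20 (5S)-allylic alcohol
Product: 21 (1S,4R,5S,8S,10Z,12R,13R)-13-acetoxy-5-hydroxy-4,8,12-trimethyl-1-(prop-1-en-2-yl)cyclotetradec-10-en-10-yl N,N-diisopropylcarbamate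
Conditions: Ru(OAc)2(BINAP) (2 mol %; ligand enantiomer chosen to match the substrate), H2 (10 atm), MeOH, rt, stopped after 1 equiv H2
Reagents that add atoms: none
Why: Hydroxyl-directed homogeneous hydrogenation (Noyori type): only the alkene next to the coordinating C5–OH binds the catalyst, so the isolated isopropenyl group and the enol carbamate stay, and H2 is delivered on the face of the conformer that avoids A(1,2) strain between C6 and C3, giving the 4,5-anti product (4R).

**Step 12**
Reactants: 21 saturated alcohol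
Product: 22 (1S,4R,5S,8S,10Z,12R,13R)-5,13-diacetoxy-4,8,12-trimethyl-1-(prop-1-en-2-yl)cyclotetradec-10-en-10-yl N,N-diisopropylcarbamate
Conditions: Ac2O, DMAP (cat.), pyridine, CH2Cl2, rt
Reagents that add atoms: acetic anhydride, CC(=O)OC(C)=O
Why: DMAP-catalysed acyl transfer acetylates the only free hydroxyl with retention at C5.

**Step 13**
Reactants: 22 diacetoxy enol carbamate
Product: 23 (1S,4R,5S,8S,12R,13R)-5,13-diacetoxy-4,8,12-trimethyl-1-(prop-1-en-2-yl)cyclotetradecan-10-one (target)
Conditions: Hg(OAc)2 (5 mol %), MeSO3H (1.1 equiv), THF–H2O (9:1), 0 °C→rt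
Reagents that add atoms: water, O
Why: Hoppe-type acid solvolysis of the enol carbamate: electrophilic attack at C11, capture of water at C10 and loss of iPr2NCO2H (as iPr2NH and CO2) free the ketone; neither α-carbon of C10 is stereogenic, and alkyl-substituted alkenes are known to survive this deblocking.

**Compound list**
1 | (S)-(−)-limonene | C=C(C)[C@@H]1CC=C(C)CC1 | starting material
2 | (4S)-limonene 1,2-oxide (cis/trans mixture) | C=C(C)[C@@H]1CC2OC2(C)CC1 | intermediate (not isolated)
3 | (3S)-6-oxo-3-(prop-1-en-2-yl)heptanal | C=C(C)[C@H](CC=O)CCC(C)=O | intermediate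
4 | (S)-(−)-citronellal | O=CC[C@@H](C)CCC=C(C)C | starting material
5 | propyne | CC#C | starting material
6 | dicyclohexyl[(E)-prop-1-enyl]borane | C/C=C/B(C1CCCCC1)C1CCCCC1 | intermediate (not isolated)
7 | ethyl[(E)-prop-1-enyl]zinc | C/C=C/[Zn]CC | intermediate (not isolated)
8 | (2E,4S,6S)-6,10-dimethylundeca-2,9-dien-4-ol | C/C=C/[C@@H](O)C[C@@H](C)CCC=C(C)C | intermediate
9 | (2E,4S,6S)-6,10-dimethylundeca-2,9-dien-4-yl N,N-diisopropylcarbamate | C/C=C/[C@@H](OC(=O)N(C(C)C)C(C)C)C[C@@H](C)CCC=C(C)C | intermediate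
10 | 4-lithio derivative of 9 (Li in the place of H, retention) | C/C=C/[C@@]([Li])(OC(=O)N(C(C)C)C(C)C)C[C@@H](C)CCC=C(C)C | intermediate (not isolated)
11 | 4-(triisopropoxytitanio) derivative of 9 (Ti on the opposite face, inversion) | C/C=C/[C@]([Ti](OC(C)C)(OC(C)C)OC(C)C)(OC(=O)N(C(C)C)C(C)C)C[C@@H](C)CCC=C(C)C | intermediate (not isolated)
12 | homoaldol adduct (12R,13S; Z) | CC(=O)CC[C@H](C(C)=C)C[C@H](O)[C@H](C)/C=C(\OC(=O)N(C(C)C)C(C)C)C[C@@H](C)CCC=C(C)C | intermediate
13 | inverted acetate (12R,13R) | CC(=O)CC[C@H](C(C)=C)C[C@@H](OC(C)=O)[C@H](C)/C=C(\OC(=O)N(C(C)C)C(C)C)C[C@@H](C)CCC=C(C)C | intermediate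
14 | kinetic lithium enolate of 13 | C=C(O[Li])CC[C@H](C(C)=C)C[C@@H](OC(C)=O)[C@H](C)/C=C(\OC(=O)N(C(C)C)C(C)C)C[C@@H](C)CCC=C(C)C | intermediate (not isolated)
15 | vinyl triflate | C=C(OS(=O)(=O)C(F)(F)F)CC[C@H](C(C)=C)C[C@@H](OC(C)=O)[C@H](C)/C=C(\OC(=O)N(C(C)C)C(C)C)C[C@@H](C)CCC=C(C)C | intermediate
16 | prenyl epoxide of 15 (epimers at the epoxide CH, lost in the cleavage) | C=C(OS(=O)(=O)C(F)(F)F)CC[C@H](C(C)=C)C[C@@H](OC(C)=O)[C@H](C)/C=C(\OC(=O)N(C(C)C)C(C)C)C[C@@H](C)CCC1OC1(C)C | intermediate (not isolated)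
17 | aldehyde vinyl triflate | C=C(OS(=O)(=O)C(F)(F)F)CC[C@H](C(C)=C)C[C@@H](OC(C)=O)[C@H](C)/C=C(\OC(=O)N(C(C)C)C(C)C)C[C@@H](C)CCC=O | intermediate
18 | macrocyclic 4-methylidene-5-ol (C5 epimers) | C=C(C)[C@H]1CCC(=C)C(O)CC[C@H](C)C/C(OC(=O)N(C(C)C)C(C)C)=C/[C@@H](C)[C@H](OC(C)=O)C1 | intermediate
19 | macrocyclic α-methylene ketone | C=C(C)[C@H]1CCC(=C)C(=O)CC[C@H](C)C/C(OC(=O)N(C(C)C)C(C)C)=C/[C@@H](C)[C@H](OC(C)=O)C1 | intermediate
20 | (5S)-allylic alcohol | C=C(C)[C@H]1CCC(=C)[C@@H](O)CC[C@H](C)C/C(OC(=O)N(C(C)C)C(C)C)=C/[C@@H](C)[C@H](OC(C)=O)C1 | intermediate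
21 | (4R,5S)-alcohol | C=C(C)[C@H]1CC[C@@H](C)[C@@H](O)CC[C@H](C)C/C(OC(=O)N(C(C)C)C(C)C)=C/[C@@H](C)[C@H](OC(C)=O)C1 | intermediate
22 | diacetoxy enol carbamate | C=C(C)[C@H]1CC[C@@H](C)[C@@H](OC(C)=O)CC[C@H](C)C/C(OC(=O)N(C(C)C)C(C)C)=C/[C@@H](C)[C@H](OC(C)=O)C1 | intermediate
23 | CNP0328624.1 | C=C(C)[C@H]1CC[C@@H](C)[C@@H](OC(C)=O)CC[C@H](C)CC(=O)C[C@@H](C)[C@H](OC(C)=O)C1 | target

**Totals**
Total steps: 13. Longest linear sequence: 12 (steps 2–13, from 4).

**Three steps most likely to fail, with fallbacks**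

Step 4. The deprotonation may be slow or may lose configuration, and the reagent mixture meets an enolisable keto aldehyde. The fallback makes the homoenolate an isolable allylstannane. It sets out again from 4 and 5. The alkenylzinc addition is run with (−)-MIB to give the C10-epimeric (2E,4R,6S)-6,10-dimethylundeca-2,9-dien-4-ol F1, which is carbamoylated to the (4R)-carbamate F2. n-BuLi/TMEDA converts this into the lithio compound F3. Bu3SnCl traps F3 at C12 (anti-SE2′) as the chromatographable (Z)-γ-stannyl enol carbamate F4. TiCl4 at −78 °C (a second anti-SE2′) turns this into the trichlorotitanium homoenolate F5, which has the same C10 configuration as 11. F5 adds to 3 through the same chair and comes back to the route at 12.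

Step 11. The isopropenyl group may be reduced as well, or the face selectivity may be low. The fallback sets C4 at the ketone stage, where no H2 is used. It sets out from 19. Conjugate reduction with [(Ph3P)CuH]6 touches only the enone and gives the (4R)-α-methyl ketone F6 together with the (4S)-epimer F7. The two are separated, and the (4S)-epimer is recycled by DBU equilibration. LiBH(s-Bu)3 at −78 °C then reduces F6 under Felkin–Anh control to the 4,5-anti alcohol. This skips step 10 and comes back to the route at 21.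

Step 13. The acid may hydrate the isopropenyl group or cleave an acetate before the hindered enol carbamate has reacted. The fallback unmasks the ketone with a nucleophile before the acetates are final. It sets out from 21. Excess MeLi (Et2O, 0 °C→rt) attacks the acetate and the carbamoyl carbonyl to give the trilithium enolate bis-alkoxide F8. As an enolate, F8 is protected from further addition. An aqueous quench gives the dihydroxy ketone F9, and Ac2O/DMAP/pyridine acetylates both hydroxyls, coming back to the route at 23.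

**Further compounds**
F1 | step 4 | (2E,4R,6S)-6,10-dimethylundeca-2,9-dien-4-ol | C/C=C/[C@H](O)C[C@@H](C)CCC=C(C)C
F2 | step 4 | (2E,4R,6S)-6,10-dimethylundeca-2,9-dien-4-yl N,N-diisopropylcarbamate | C/C=C/[C@H](OC(=O)N(C(C)C)C(C)C)C[C@@H](C)CCC=C(C)C
F3 | step 4 | 4-lithio derivative of F2 (retention) | C/C=C/[C@]([Li])(OC(=O)N(C(C)C)C(C)C)C[C@@H](C)CCC=C(C)C
F4 | step 4 | (Z)-γ-(tributylstannyl) enol carbamate, (S) at the tin-bearing carbon | CCCC[Sn](CCCC)(CCCC)[C@@H](C)/C=C(\OC(=O)N(C(C)C)C(C)C)C[C@@H](C)CCC=C(C)C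
F5 | step 4 | 4-(trichlorotitanio) allyl carbamate | C/C=C/[C@]([Ti](Cl)(Cl)Cl)(OC(=O)N(C(C)C)C(C)C)C[C@@H](C)CCC=C(C)C
F6 | step 11 | (4R)-4-methyl-5-oxo macrocycle | C=C(C)[C@H]1CC[C@@H](C)C(=O)CC[C@H](C)C/C(OC(=O)N(C(C)C)C(C)C)=C/[C@@H](C)[C@H](OC(C)=O)C1
F7 | step 11 | (4S)-4-methyl-5-oxo macrocycle | C=C(C)[C@H]1CC[C@H](C)C(=O)CC[C@H](C)C/C(OC(=O)N(C(C)C)C(C)C)=C/[C@@H](C)[C@H](OC(C)=O)C1
F8 | step 13 | trilithium enolate bis-alkoxide | C=C(C)[C@H]1CC[C@@H](C)[C@@H](O[Li])CC[C@H](C)C/C(O[Li])=C/[C@@H](C)[C@H](O[Li])C1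
F9 | step 13 | (1S,4R,5S,8S,12R,13R)-5,13-dihydroxy-4,8,12-trimethyl-1-(prop-1-en-2-yl)cyclotetradecan-10-one | C=C(C)[C@H]1CC[C@@H](C)[C@@H](O)CC[C@H](C)CC(=O)C[C@@H](C)[C@H](O)C1
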